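**Assumptions (one line each)**
- The facial sense of the new catalytic step (Step 6) cannot be predicted; both catalyst antipodes are screened and the one giving (R) at the peroxide carbon is used.
- Target numbering is used throughout: C1 ester, C2 (R), C3 (S, dioxane CH), C6 (R, dioxane quaternary C); the 2-Me/3-O relationship is syn, and the C3 side chain is cis to the C6 methyl.

## Retrosynthetic overview
1. Target ⇐ vinyl dioxane 15 by cleaving the vinyl group to CO2Me (C1).
2. The 1,2-dioxane (the only ring formed; the cyclohexenone ring comes intact from β-ionone) ⇐ 6-exo-tet SN2 of the C6–OOH on a C3 mesylate, with inversion at C3.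
3. C2/C3 ⇐ anti-selective Brown (E)-crotylboration of aldehyde 10.
4. C6 tertiary peroxide and the C5–C6 bond ⇐ proposed catalytic asymmetric allylation of a ketone-derived peroxycarbenium ion (new step).
5. Peroxyketal 6 ⇐ 4-oxo-7,8-dihydro-β-ionone ⇐ β-ionone.

## Route

**Step 1**
Reactants: 1, β-ionone
Product: 2, 4-oxo-β-ionone
Conditions: t-BuOOH (70% aq), cat. Rh2(cap)4, K2CO3, CH2Cl2, rt
Reagents that add atoms: tert-butyl hydroperoxide, CC(C)(C)OO (oxygen)
Why: Radical allylic C–H oxidation at the only ring allylic CH2 gives the enone; the electron-poor dienone is not epoxidised.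

**Step 2**
Reactants: 2, 4-oxo-β-ionone
Product: 3, 2,4,4-trimethyl-3-(3-oxobutyl)cyclohex-2-en-1-one
Conditions: H2 (1 atm), 5% Pd/C, EtOAc, rt, stopped at 1 equiv uptake
Reagents that add atoms: none
Why: Chemoselective catalytic hydrogenation; the unhindered disubstituted side-chain alkene reduces far faster than the tetrasubstituted ring enone alkene.

**Step 3**
Reactants: 3
Product: 4, 2,4,4-trimethyl-3-(3-methylbut-3-en-1-yl)cyclohex-2-en-1-one
Conditions: Zn, CH2Br2, TiCl4, THF/CH2Cl2, 0 °C → rt
Reagents that add atoms: dibromomethane, BrCBr (CH2)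
Why: Takai–Lombardo methylenation is non-basic and selects the unhindered saturated methyl ketone over the hindered conjugated ring ketone.

**Step 4**
Reactants: 4
Product: 5, rac-3-(3-hydroperoxy-3-methoxybutyl)-2,4,4-trimethylcyclohex-2-en-1-one
Conditions: O3, CH2Cl2/MeOH 4:1, −78 °C (Sudan Red 7B endpoint); N2 purge
Reagents that add atoms: ozone, [O-][O+]=O; methanol, CO
Why: Criegee ozonolysis in methanol; ozone takes the electron-rich 1,1-disubstituted alkene before the enone, and MeOH traps the ketone oxide as the α-methoxy hydroperoxide (racemic centre, erased in Step 6).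

**Step 5**
Reactants: 5
Product: 6, rac-3-{3-[(tert-butyldimethylsilyl)peroxy]-3-methoxybutyl}-2,4,4-trimethylcyclohex-2-en-1-one
Conditions: TBSCl, imidazole, DMF, 0 °C
Reagents that add atoms: tert-butyldimethylsilyl chloride, CC(C)(C)[Si](C)(C)Cl
Why: Standard O-silylation of the acidic hydroperoxide OH gives a stable silyl monoperoxyketal.

**Step 6 (proposed new step)**
Reactants: 6; 7, allyltrimethylsilane
Product: 8, 3-{(3R)-3-[(tert-butyldimethylsilyl)peroxy]-3-methylhex-5-en-1-yl}-2,4,4-trimethylcyclohex-2-en-1-one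
Conditions: 7 (3 equiv), chiral BINOL-derived imidodiphosphorimidate (IDPi, N-Tf core) 3 mol %, toluene, −78 °C; Et3N quench
Reagents that add atoms: allyltrimethylsilane, C=CC[Si](C)(C)C (allyl)
Why: Proposed new method: the silylated IDPi (formed in situ from the acid and allyl-TMS) abstracts the more basic OMe of 6 as TMSOMe to give a silylperoxycarbenium ion [R(Me)C=O+–OTBS] held as a contact ion pair in the confined chiral anion, which distinguishes CH3 from the CH2CH2-enone arm and exposes one face to allyl-TMS, and β-silyl loss then regenerates the silylium catalyst, forming the C5–C6 bond and the (R) tertiary peroxide centre; the closest known reactions are achiral SnCl4/TiCl4/TMSOTf allylations of monoperoxyketals via peroxycarbenium ions and IDPi-catalysed asymmetric Hosomi–Sakurai/Mukaiyama additions to aldehyde- and methyl-ketone-derived oxocarbenium ions.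

**Step 7**
Reactants: 8
Product: 9, 3-{(3R)-3-[(tert-butyldimethylsilyl)peroxy]-6-hydroxy-3-methylhexyl}-2,4,4-trimethylcyclohex-2-en-1-one
Conditions: 9-BBN (1.1 equiv), THF, 0 °C → rt; NaBO3·4H2O, THF/H2O, rt
Reagents that add atoms: sodium perborate, O=BO[O-].[Na+] (oxygen; 9-BBN supplies only H)
Why: Anti-Markovnikov hydroboration–oxidation of the monosubstituted alkene, which reacts faster than the hindered enone carbonyl; perborate is mild enough for the silyl peroxide.

**Step 8**
Reactants: 9
Product: 10, (4R)-4-[(tert-butyldimethylsilyl)peroxy]-4-methyl-6-(2,6,6-trimethyl-3-oxocyclohex-1-en-1-yl)hexanal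
Conditions: Dess–Martin periodinane, NaHCO3, CH2Cl2, 0 °C → rt
Reagents that add atoms: none
Why: Dess–Martin oxidation of the primary alcohol under neutral conditions that leave the silyl peroxide and enone untouched.

**Step 9**
Reactants: 10; 11, trans-2-butene (used as its in-situ (E)-crotylborane)
Product: 12, 3-{(3R,6R,7S)-3-[(tert-butyldimethylsilyl)peroxy]-6-hydroxy-3,7-dimethylnon-8-en-1-yl}-2,4,4-trimethylcyclohex-2-en-1-one (target numbering: 3R-OH, 2S-Me, anti)
Conditions: 11, n-BuLi, KOt-Bu, THF, −78 → −45 °C; (−)-Ipc2BOMe [from (+)-α-pinene], −78 °C; BF3·OEt2; then 10, −78 °C; ethanolamine work-up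
Reagents that add atoms: (−)-(E)-crotyldiisopinocampheylborane, C/C=C/CB(C1CC2CC(C1C)C2(C)C)C1CC2CC(C1C)C2(C)C (crotyl)
Why: Brown crotylboration through a closed chair (Zimmerman–Traxler) transition state; the E-crotyl geometry gives the anti relationship and the (−)-Ipc ligands direct Si-face attack (reagent control, (R)-carbinol), and the enone ketone is inert at −78 °C.

**Step 10**
Reactants: 12
Product: 13, the C6-methanesulfonate of 12 (same 3R,6R,7S configuration)
Conditions: MsCl, Et3N, CH2Cl2, 0 °C
Reagents that add atoms: methanesulfonyl chloride, CS(=O)(=O)Cl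
Why: Sulfonylation of the secondary alcohol with retention installs the leaving group at C3 (target numbering).

**Step 11**
Reactants: 13
Product: 14, the free tertiary hydroperoxide mesylate (3R,6R,7S)
Conditions: TBAF/AcOH (1:1), THF, 0 °C
Reagents that add atoms: none
Why: Buffered fluoride cleaves the Si–O bond of the silyl peroxide selectively without touching the mesylate.

**Step 12**
Reactants: 14
Product: 15, 3-{2-[(3R,6S)-6-[(2S)-but-3-en-2-yl]-3-methyl-1,2-dioxan-3-yl]ethyl}-2,4,4-trimethylcyclohex-2-en-1-one (target numbering 2S,3S,6R)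
Conditions: KOt-Bu (1.0 equiv), 18-crown-6, THF, 0 °C
Reagents that add atoms: none
Why: Intramolecular 6-exo-tet SN2 alkylation of the hydroperoxide anion on the secondary mesylate closes the 1,2-dioxane with clean inversion at C3 (R → S); one equivalent of base limits E2 and Kornblum–DeLaMare side reactions, and addition to the hindered enone β-carbon is reversible and disfavoured.

**Step 13**
Reactants: 15
Product: 16, (2R)-2-[(3S,6R)-6-methyl-6-[2-(2,6,6-trimethyl-3-oxocyclohex-1-en-1-yl)ethyl]-1,2-dioxan-3-yl]propanal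
Conditions: O3, CH2Cl2, −78 °C (Sudan Red 7B endpoint); Me2S, −78 °C → rt; used at once
Reagents that add atoms: ozone, [O-][O+]=O
Why: Reductive ozonolysis of the terminal vinyl group, which reacts faster than the electron-poor tetrasubstituted enone; the dialkyl peroxide is inert to Me2S.

**Step 14**
Reactants: 16
Product: 17, (2R)-2-[(3S,6R)-6-methyl-6-[2-(2,6,6-trimethyl-3-oxocyclohex-1-en-1-yl)ethyl]-1,2-dioxan-3-yl]propanoic acid
Conditions: NaClO2, NaH2PO4, 2-methyl-2-butene, t-BuOH/H2O, 0 °C → rt
Reagents that add atoms: sodium chlorite, [O-]Cl=O.[Na+] (oxygen)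
Why: Pinnick oxidation is mildly acidic, so C2 is not epimerised and the β-peroxide is not eliminated.

**Step 15**
Reactants: 17
Product: 18, methyl diacarnoate A
Conditions: TMSCHN2, PhMe/MeOH, 0 °C
Reagents that add atoms: trimethylsilyldiazomethane, C[Si](C)(C)C=[N+]=[N-] (methyl carbon)
Why: Base-free diazoalkane esterification avoids Kornblum–DeLaMare cleavage of the dioxane and C2 epimerisation.

## Compound list
1 | β-ionone, (E)-4-(2,6,6-trimethylcyclohex-1-en-1-yl)but-3-en-2-one | CC(=O)/C=C/C1=C(C)CCCC1(C)C | starting material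
2 | 4-oxo-β-ionone | CC(=O)/C=C/C1=C(C)C(=O)CCC1(C)C | intermediate
3 | 2,4,4-trimethyl-3-(3-oxobutyl)cyclohex-2-en-1-one | CC(=O)CCC1=C(C)C(=O)CCC1(C)C | intermediate
4 | 2,4,4-trimethyl-3-(3-methylbut-3-en-1-yl)cyclohex-2-en-1-one | CC(=C)CCC1=C(C)C(=O)CCC1(C)C | intermediate
5 | rac-3-(3-hydroperoxy-3-methoxybutyl)-2,4,4-trimethylcyclohex-2-en-1-one | COC(C)(OO)CCC1=C(C)C(=O)CCC1(C)C | intermediate
6 | rac-3-{3-[(tert-butyldimethylsilyl)peroxy]-3-methoxybutyl}-2,4,4-trimethylcyclohex-2-en-1-one | COC(C)(OO[Si](C)(C)C(C)(C)C)CCC1=C(C)C(=O)CCC1(C)C | intermediate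
7 | allyltrimethylsilane | C=CC[Si](C)(C)C | starting material
8 | 3-{(3R)-3-[(TBS)peroxy]-3-methylhex-5-en-1-yl}-2,4,4-trimethylcyclohex-2-en-1-one | C=CC[C@@](C)(CCC1=C(C)C(=O)CCC1(C)C)OO[Si](C)(C)C(C)(C)C | intermediate
9 | 3-{(3R)-3-[(TBS)peroxy]-6-hydroxy-3-methylhexyl}-2,4,4-trimethylcyclohex-2-en-1-one | OCCC[C@@](C)(CCC1=C(C)C(=O)CCC1(C)C)OO[Si](C)(C)C(C)(C)C | intermediate
10 | (4R)-4-[(TBS)peroxy]-4-methyl-6-(2,6,6-trimethyl-3-oxocyclohex-1-en-1-yl)hexanal | O=CCC[C@@](C)(CCC1=C(C)C(=O)CCC1(C)C)OO[Si](C)(C)C(C)(C)C | intermediate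
11 | trans-2-butene | C/C=C/C | starting material
12 | 3-{(3R,6R,7S)-3-[(TBS)peroxy]-6-hydroxy-3,7-dimethylnon-8-en-1-yl}-2,4,4-trimethylcyclohex-2-en-1-one | C=C[C@H](C)[C@H](O)CC[C@@](C)(CCC1=C(C)C(=O)CCC1(C)C)OO[Si](C)(C)C(C)(C)C | intermediate
13 | (3R,6R,7S)-6-methanesulfonate of 12 | C=C[C@H](C)[C@H](OS(C)(=O)=O)CC[C@@](C)(CCC1=C(C)C(=O)CCC1(C)C)OO[Si](C)(C)C(C)(C)C | intermediate
14 | (3R,6R,7S)-3-hydroperoxy-6-mesyloxy analogue of 13 | C=C[C@H](C)[C@H](OS(C)(=O)=O)CC[C@@](C)(CCC1=C(C)C(=O)CCC1(C)C)OO | intermediate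
15 | 3-{2-[(3R,6S)-6-[(2S)-but-3-en-2-yl]-3-methyl-1,2-dioxan-3-yl]ethyl}-2,4,4-trimethylcyclohex-2-en-1-one | C=C[C@H](C)[C@@H]1CC[C@@](C)(CCC2=C(C)C(=O)CCC2(C)C)OO1 | intermediate
16 | (2R)-2-[(3S,6R)-6-methyl-6-[2-(2,6,6-trimethyl-3-oxocyclohex-1-en-1-yl)ethyl]-1,2-dioxan-3-yl]propanal | O=C[C@H](C)[C@@H]1CC[C@@](C)(CCC2=C(C)C(=O)CCC2(C)C)OO1 | intermediate
17 | (2R)-2-[(3S,6R)-6-methyl-6-[2-(2,6,6-trimethyl-3-oxocyclohex-1-en-1-yl)ethyl]-1,2-dioxan-3-yl]propanoic acid | OC(=O)[C@H](C)[C@@H]1CC[C@@](C)(CCC2=C(C)C(=O)CCC2(C)C)OO1 | intermediate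
18 | methyl diacarnoate A, methyl (2R)-2-[(3S,6R)-6-methyl-6-[2-(2,6,6-trimethyl-3-oxocyclohex-1-en-1-yl)ethyl]-1,2-dioxan-3-yl]propanoate | COC(=O)[C@H](C)[C@@H]1CC[C@@](C)(CCC2=C(C)C(=O)CCC2(C)C)OO1 | target

## Summary
Total steps: 15. Longest linear sequence: 15 (β-ionone 1 → 18); allyltrimethylsilane and trans-2-butene are used as purchased.

Three steps most likely to fail, each with a fallback that changes the approach:

1. **Step 6 (new asymmetric peroxycarbenium allylation).** Risks are low ee, ionisation of the silylperoxy group instead of OMe (giving the allyl methyl ether), or Criegee-type rearrangement. Fallback (known chemistry): run the established achiral SnCl4- or TiCl4-mediated allylation of peroxyketal 6 to give rac-8, carry it through the reagent-controlled crotylation (Step 9), and separate the two C6-epimeric diastereomers by chromatography at 12 or 15. This costs at most 50% of material, and the desired isomer then carries the enantiopurity of the crotylation.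

2. **Step 12 (6-exo-tet peroxide SN2 at a branched secondary mesylate).** Risks are E2 to the conjugated diene and base-induced Kornblum–DeLaMare cleavage of the product. Fallback: close the ring by conjugate addition instead. Aldehyde 10 is olefinated with methyl 2-(triphenylphosphoranylidene)propanoate to the (E)-α-methyl enoate, desilylated, and cyclised by the known base-mediated intramolecular peroxy-Michael addition (Et2NH, CF3CH2OH). The (2R,3S,6R) diastereomer is then separated; the diastereoselectivity is lower but the oxidation-state changes of Steps 13–15 are avoided.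

3. **Step 7 (hydroboration in the presence of the enone and the silyl peroxide).** Risks are 1,2-reduction of the enone and O–O reduction by the borane. Fallback: cross-metathesis of 8 with vinylboronic acid pinacol ester (Hoveyda–Grubbs II, CH2Cl2, 40 °C), then NaBO3 oxidation of the alkenyl boronate. This gives aldehyde 10 directly with no B–H reagent and replaces Steps 7–8.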